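**Retrosynthetic overview**

The two esters are put on last; the C4 carbinol comes from isopropyl addition to a C4 cyclopentanone, and the C4–O / C5–H / C6–O triad is relayed from one allylic alcohol of a bicyclic dienone.
The strategy rests on the seven-membered ring (C1, C5, C6, C7, C8, C9, C10): its C8=C9 double bond lies β,γ to the oxygen-bearing C6, so the C7–C8 bond can be cut into the α-carbon (C7) of a C6 methyl ketone enolate and the iodine-bearing carbon (C8) of a (Z)-alkenyl iodide.
Ring order: the five-membered ring (C1–C5) is there from 2-methylcyclopentane-1,3-dione (C1 by alkylation, C1/C2 configuration by desymmetrising reduction); the seven-membered ring is closed second, by palladium-mediated C7–C8 coupling of an acetylcyclopentene.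
After ring closure: catalyst-controlled C6 reduction, hydroxyl-directed C4=C5 epoxidation, stereospecific 1,2-hydride shift to C5, anti-selective Tishchenko reduction at C6, organocerium addition at C4, then the esters.

Key step: step 9

Numbering used for all bicyclic compounds: C1 = quaternary ring-fusion carbon carrying CH3, C2 = carbon carrying the angelate oxygen, C3 = CH2, C4 = isopropyl carbinol carbon, C5 = ring-fusion CH, C6 = carbon carrying the aroyloxy group, C7 = CH2, C8(CH3)=C9, C10 = CH2. α is the face of the C1 methyl group, β the opposite face.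

Remark: the target SMILES is read as the cis-fused hydroazulene (1R,2S,4S,5R,6R) with C1–CH3, C5–H, the C4 isopropyl group and C6–O on the α face and C2–O and C4–OH on the β face. Because C5–H is cis to the C1 methyl and a C6 ketone with the C8=C9 olefin cannot be base-equilibrated without olefin migration, C5–H is delivered by a stereospecific hydride shift and not by enolate protonation.

**Route**

Step 1
Reactants: 1 but-2-yn-1-ol
Product: 3 (Z)-3-iodobut-2-en-1-ol, via cyclic alkenylaluminate 2 (not isolated)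
Conditions: NaAlH2(OCH2CH2OMe)2 (Red-Al), Et2O, 0 °C → rt; then I2, THF, −78 → 0 °C
Reagents that add atoms: iodine, II; sodium bis(2-methoxyethoxy)aluminium dihydride, [Na+].[AlH2-](OCCOC)OCCOC (aluminium in 2 only)
Why: Hydroxyl-directed trans-hydroalumination of the propargylic alcohol places aluminium on C3 in a five-membered alanate, and iodinolysis of the C–Al bond with retention should give the Z iodoalkene.

Step 2
Reactants: 3 (Z)-3-iodobut-2-en-1-ol
Product: 4 (Z)-1-bromo-3-iodobut-2-ene
Conditions: CBr4, PPh3, CH2Cl2, 0 °C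
Reagents that add atoms: carbon tetrabromide, BrC(Br)(Br)Br
Why: Appel reaction at the primary allylic carbon under neutral conditions, which leaves the alkenyl iodide and its geometry untouched.

Step 3
Reactants: 4 (Z)-1-bromo-3-iodobut-2-ene; 5 2-methylcyclopentane-1,3-dione
Product: 6 2-[(Z)-3-iodobut-2-en-1-yl]-2-methylcyclopentane-1,3-dione
Conditions: NaOH (1 M aq, 1.0 equiv), Bu4NI (cat.), rt
Reagents that add atoms: none
Why: C-alkylation of the sodium enolate of the cyclic 1,3-dione with an allylic bromide in water, where hydrogen bonding to the enolate oxygens favours carbon over oxygen attack.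

Step 4
Reactants: 6 2-[(Z)-3-iodobut-2-en-1-yl]-2-methylcyclopentane-1,3-dione
Product: 7 (2S,3S)-3-hydroxy-2-[(Z)-3-iodobut-2-en-1-yl]-2-methylcyclopentan-1-one
Conditions: (R)-2-methyl-CBS-oxazaborolidine (20 mol%), catecholborane (1.2 equiv), toluene, −78 °C
Reagents that add atoms: none
Why: Desymmetrising Corey–Bakshi–Shibata reduction in which the (R)-catalyst (quaternary carbon as the large group) should give the S carbinol and hydride enters on the methyl face, anti to the larger iodobutenyl group, so one carbonyl is reduced and both the carbinol centre (C2 of the target) and the quaternary centre (C1) are fixed with OH cis to the side chain.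

Step 5
Reactants: 7 (2S,3S)-3-hydroxy-2-[(Z)-3-iodobut-2-en-1-yl]-2-methylcyclopentan-1-one
Product: 8 (2S,3S)-3-(tert-butyldimethylsilyloxy)-2-[(Z)-3-iodobut-2-en-1-yl]-2-methylcyclopentan-1-one
Conditions: TBSCl, imidazole, DMF, rt
Reagents that add atoms: tert-butyldimethylsilyl chloride, CC(C)(C)[Si](C)(C)Cl
Why: Standard silylation of the secondary alcohol; the quaternary α-carbon excludes dehydration of the β-hydroxy ketone.

Step 6
Reactants: 8 (2S,3S)-3-(tert-butyldimethylsilyloxy)-2-[(Z)-3-iodobut-2-en-1-yl]-2-methylcyclopentan-1-one; 9 ethynylmagnesium bromide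
Product: 10 (2S,3S)-3-(tert-butyldimethylsilyloxy)-1-ethynyl-2-[(Z)-3-iodobut-2-en-1-yl]-2-methylcyclopentan-1-ol (both C1 epimers)
Conditions: HC≡CMgBr (3 equiv), THF, 0 °C → rt
Reagents that add atoms: none
Why: 1,2-Addition of a small, weakly basic alkynyl Grignard reagent to the hindered cyclopentanone; the new carbinol centre is removed in step 7, so its configuration is irrelevant.

Step 7
Reactants: 10 (2S,3S)-3-(tert-butyldimethylsilyloxy)-1-ethynyl-2-[(Z)-3-iodobut-2-en-1-yl]-2-methylcyclopentan-1-ol
Product: 11 (4S,5R)-4-(tert-butyldimethylsilyloxy)-1-ethynyl-5-[(Z)-3-iodobut-2-en-1-yl]-5-methylcyclopent-1-ene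
Conditions: Martin sulfurane Ph2S[OC(CF3)2Ph]2, CH2Cl2, 0 °C → rt
Reagents that add atoms: none
Why: Neutral dehydration of the tertiary propargylic alcohol, which can only run towards the ring CH2 because the other neighbour is quaternary; it replaces the acidic Rupe conditions that the silyl ether would not survive.

Step 8
Reactants: 11 (4S,5R)-4-(tert-butyldimethylsilyloxy)-1-ethynyl-5-[(Z)-3-iodobut-2-en-1-yl]-5-methylcyclopent-1-ene
Product: 12 1-[(4S,5R)-4-(tert-butyldimethylsilyloxy)-5-[(Z)-3-iodobut-2-en-1-yl]-5-methylcyclopent-1-en-1-yl]ethan-1-one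
Conditions: Ph3PAuNTf2 (2 mol%), H2O (5 equiv), 1,4-dioxane, 60 °C
Reagents that add atoms: water, O
Why: Gold-catalysed Markovnikov hydration of the terminal alkyne of the conjugated enyne gives the methyl ketone (the Rupe product); the electron-poor iodoalkene is not expected to attack the activated alkyne.

Step 9
Reactants: 12 1-[(4S,5R)-4-(tert-butyldimethylsilyloxy)-5-[(Z)-3-iodobut-2-en-1-yl]-5-methylcyclopent-1-en-1-yl]ethan-1-one
Product: 14 bicyclic dienone (1R,2S): 2β-(tert-butyldimethylsilyloxy)-1α,8-dimethyl; C4=C5; C6 ketone; C8=C9, via potassium enolate 13 (not isolated)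
Conditions: KN(SiMe3)2 (2.2 equiv), THF, −78 °C; then Pd(PPh3)4 (10 mol%), −78 °C → rt; AcOH quench at −78 °C
Reagents that add atoms: potassium bis(trimethylsilyl)amide, C[Si](C)(C)[N-][Si](C)(C)C.[K+] (potassium in 13 only)
Why: KN(SiMe3)2 at −78 °C removes a methyl proton (C7) irreversibly to give the cross-conjugated enolate 13; zerovalent palladium then inserts into the C8–I bond with retention, the enolate replaces iodide on palladium, and C–C reductive elimination from the eight-membered palladacycle (Pd, C8, C9, C10, C1, C5, C6, C7) closes the seven-membered ring. The closest known reaction type is the palladium-catalysed intramolecular α-alkenylation of ketone enolates with alkenyl halides, known for five- and six-membered rings and used here for a cycloheptene. No stereocentre is formed and C1 and C2 are not touched. The step needs site selectivity: C5 has no hydrogen because it is part of the C4=C5 enone, and kinetic deprotonation with excess amide base and no proton source avoids the extended C3 dienolate, which would attack through C5 to a five-membered ring or expel the C2 silyloxy group. It also needs the olefin to stay Z at C8=C9: retention in the oxidative addition keeps C10 and C7 cis, and the second equivalent of base holds the more acidic product as its dienolate, which the cold AcOH quench protonates at C7.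

Step 10
Reactants: 14 bicyclic dienone (1R,2S)
Product: 15 6β-allylic alcohol (6S): 2β-silyloxy; C4=C5; C8=C9
Conditions: (R)-2-methyl-CBS-oxazaborolidine (20 mol%), catecholborane (1.5 equiv), toluene, −78 °C
Reagents that add atoms: none
Why: Corey–Bakshi–Shibata reduction of an α-substituted cyclic enone with the alkenyl carbon C5 as the large group, so the (R)-catalyst should give the 6S (β) alcohol by reagent control; this temporary centre steers steps 11 and 12, and the low temperature avoids conjugate reduction and hydroboration.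

Step 11
Reactants: 15 6β-allylic alcohol (6S)
Product: 16 4β,5β-epoxy-6β-alcohol
Conditions: VO(acac)2 (5 mol%), t-BuOOH (1.2 equiv), CH2Cl2, 0 °C
Reagents that add atoms: tert-butyl hydroperoxide, CC(C)(C)OO
Why: Vanadium-catalysed hydroxyl-directed epoxidation delivers oxygen to C4=C5 from the face of the C6 hydroxyl (β), setting C4–O β, and the allylic olefin reacts much faster than the homoallylic C8=C9.

Step 12
Reactants: 16 4β,5β-epoxy-6β-alcohol
Product: 19 4β-hydroxy-5α-H 6-ketone (cis-fused), via 6-O-trimethylsilyl epoxide 17 (not isolated), via 4-O-trimethylsilyl ketone 18 (not isolated)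
Conditions: Me3SiOTf (2.2 equiv), i-Pr2NEt (2.5 equiv), CH2Cl2, −78 → −40 °C; then citric acid, MeOH, 0 °C
Reagents that add atoms: trimethylsilyl trifluoromethanesulfonate, C[Si](C)(C)OS(=O)(=O)C(F)(F)F (silicon in 17 and 18 only)
Why: Silyl triflate-promoted semipinacol rearrangement of a 2,3-epoxy alcohol silyl ether (the non-aldol aldol process): the activated epoxide opens at the tertiary C5 while the C6 hydrogen, antiperiplanar to the C5–O bond in the syn epoxy alcohol, shifts to the α face of C5, so C5–H ends cis to the C1 methyl, C4–O stays β and C6 becomes the ketone.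

Step 13
Reactants: 19 4β-hydroxy-5α-H 6-ketone
Product: 20 4β-acetoxy-6α-alcohol
Conditions: SmI2 (20 mol%), MeCHO (6 equiv), THF, −10 °C
Reagents that add atoms: acetaldehyde, CC=O
Why: Evans–Tishchenko reduction: the samarium-bound hemiacetal formed at the C4 hydroxyl transfers hydride intramolecularly to the β face of the C6 carbonyl, giving the anti 1,3-diol monoester with C6–OH α and leaving the two oxygens differentiated.

Step 14
Reactants: 20 4β-acetoxy-6α-alcohol
Product: 21 4β-acetoxy-6α-(3,4,5-trimethoxybenzoate)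
Conditions: 3,4,5-(MeO)3C6H2COCl, Et3N, DMAP (cat.), CH2Cl2, rt
Reagents that add atoms: 3,4,5-trimethoxybenzoyl chloride, COc1cc(C(=O)Cl)cc(OC)c1OC
Why: Acylation of the only free hydroxyl group, which installs the final C6 ester with the configuration set in step 13.

Step 15
Reactants: 21 4β-acetoxy-6α-(3,4,5-trimethoxybenzoate)
Product: 22 4β-hydroxy-6α-(3,4,5-trimethoxybenzoate)
Conditions: K2CO3 (0.3 equiv), MeOH, 0 °C
Reagents that add atoms: none
Why: Methanolysis of the acetate should be much faster than that of the electron-rich, hindered aryl ester, and no enolisable carbonyl is present at this stage.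

Step 16
Reactants: 22 4β-hydroxy-6α-(3,4,5-trimethoxybenzoate)
Product: 23 4-ketone 6α-(3,4,5-trimethoxybenzoate) (5α-H)
Conditions: Dess–Martin periodinane, NaHCO3, CH2Cl2, rt
Reagents that add atoms: none
Why: Dess–Martin oxidation under buffered neutral conditions, so C5 (now α to the ketone and β to the aroyloxy group) is neither epimerised nor eliminated.

Step 17
Reactants: 23 4-ketone 6α-(3,4,5-trimethoxybenzoate)
Product: 24 4β-hydroxy-4α-isopropyl 6α-(3,4,5-trimethoxybenzoate), 2β-silyl ether
Conditions: i-PrMgCl (3 equiv), CeCl3 (3 equiv), THF, −78 °C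
Reagents that add atoms: isopropylmagnesium chloride, CC(C)[Mg]Cl
Why: Organocerium 1,2-addition (low basicity, ketone-selective) to the cyclopentanone from the α face, anti to the adjacent C5–C6 bond and to the C2 silyloxy group, which should give C4–OH β and the isopropyl group α.

Step 18
Reactants: 24 4β-hydroxy-4α-isopropyl 6α-(3,4,5-trimethoxybenzoate), 2β-silyl ether
Product: 25 2β,4β-diol 6α-(3,4,5-trimethoxybenzoate)
Conditions: HF·pyridine, THF, 0 °C → rt
Reagents that add atoms: none
Why: Fluoride-mediated cleavage of the silyl ether under mildly acidic conditions that spare the aryl ester, the tertiary alcohol and the trisubstituted olefin.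

Step 19
Reactants: 25 2β,4β-diol 6α-(3,4,5-trimethoxybenzoate)
Product: 26 CNP0112256.1
Conditions: angelic acid, 2,4,6-Cl3C6H2COCl, Et3N, toluene, rt; then 25, 75 °C
Reagents that add atoms: angelic acid, C/C=C(/C)C(=O)O
Why: Yamaguchi-type mixed-anhydride esterification without a nucleophilic catalyst keeps the Z (angelate) geometry, and only the secondary C2 hydroxyl reacts because the C4 hydroxyl is tertiary.

**Compound list**

1 | but-2-yn-1-ol | CC#CCO | starting material
2 | sodium 2,2-bis(2-methoxyethoxy)-3-methyl-2,5-dihydro-1,2-oxaluminol-2-uide (cyclic alkenylaluminate) | CC1=CCO[Al-]1(OCCOC)OCCOC.[Na+] | intermediate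
3 | (Z)-3-iodobut-2-en-1-ol | C/C(I)=C/CO | intermediate
4 | (Z)-1-bromo-3-iodobut-2-ene | C/C(I)=C/CBr | intermediate
5 | 2-methylcyclopentane-1,3-dione | CC1C(=O)CCC1=O | starting material
6 | 2-[(Z)-3-iodobut-2-en-1-yl]-2-methylcyclopentane-1,3-dione | CC1(C/C=C(/C)I)C(=O)CCC1=O | intermediate
7 | (2S,3S)-3-hydroxy-2-[(Z)-3-iodobut-2-en-1-yl]-2-methylcyclopentan-1-one | O=C1CC[C@H](O)[C@]1(C)C/C=C(/C)I | intermediate
8 | (2S,3S)-3-(tert-butyldimethylsilyloxy)-2-[(Z)-3-iodobut-2-en-1-yl]-2-methylcyclopentan-1-one | O=C1CC[C@H](O[Si](C)(C)C(C)(C)C)[C@]1(C)C/C=C(/C)I | intermediate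
9 | ethynylmagnesium bromide | C#C[Mg]Br | starting material
10 | (2S,3S)-3-(tert-butyldimethylsilyloxy)-1-ethynyl-2-[(Z)-3-iodobut-2-en-1-yl]-2-methylcyclopentan-1-ol, both C1 epimers | C#CC1(O)CC[C@H](O[Si](C)(C)C(C)(C)C)[C@]1(C)C/C=C(/C)I | intermediate
11 | (4S,5R)-4-(tert-butyldimethylsilyloxy)-1-ethynyl-5-[(Z)-3-iodobut-2-en-1-yl]-5-methylcyclopent-1-ene | C#CC1=CC[C@H](O[Si](C)(C)C(C)(C)C)[C@]1(C)C/C=C(/C)I | intermediate
12 | 1-[(4S,5R)-4-(tert-butyldimethylsilyloxy)-5-[(Z)-3-iodobut-2-en-1-yl]-5-methylcyclopent-1-en-1-yl]ethan-1-one | CC(=O)C1=CC[C@H](O[Si](C)(C)C(C)(C)C)[C@]1(C)C/C=C(/C)I | intermediate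
13 | potassium 1-[(4S,5R)-4-(tert-butyldimethylsilyloxy)-5-[(Z)-3-iodobut-2-en-1-yl]-5-methylcyclopent-1-en-1-yl]ethen-1-olate | C=C([O-])C1=CC[C@H](O[Si](C)(C)C(C)(C)C)[C@]1(C)C/C=C(/C)I.[K+] | intermediate
14 | bicyclic dienone (1R,2S): 2β-(tert-butyldimethylsilyloxy)-1α,8-dimethyl, C4=C5, C6 ketone, C8=C9 | CC(C)(C)[Si](C)(C)O[C@H]1CC=C2C(=O)CC(C)=CC[C@@]12C | intermediate
15 | 6β-allylic alcohol (6S) of 14: 2β-silyloxy, C4=C5, C8=C9 | CC(C)(C)[Si](C)(C)O[C@H]1CC=C2[C@@H](O)CC(C)=CC[C@@]12C | intermediate
16 | 4β,5β-epoxy-6β-alcohol, 2β-silyloxy, C8=C9 | CC(C)(C)[Si](C)(C)O[C@H]1C[C@H]3O[C@]32[C@@H](O)CC(C)=CC[C@@]12C | intermediate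
17 | 6-O-trimethylsilyl ether of 16 | CC(C)(C)[Si](C)(C)O[C@H]1C[C@H]3O[C@]32[C@@H](O[Si](C)(C)C)CC(C)=CC[C@@]12C | intermediate
18 | 4β-trimethylsilyloxy-5α-H 6-ketone, 2β-silyloxy, C8=C9 | CC(C)(C)[Si](C)(C)O[C@H]1C[C@@H](O[Si](C)(C)C)[C@H]2C(=O)CC(C)=CC[C@@]12C | intermediate
19 | 4β-hydroxy-5α-H 6-ketone (cis-fused), 2β-silyloxy, C8=C9 | CC(C)(C)[Si](C)(C)O[C@H]1C[C@@H](O)[C@H]2C(=O)CC(C)=CC[C@@]12C | intermediate
20 | 4β-acetoxy-6α-alcohol, 5α-H, 2β-silyloxy | CC(C)(C)[Si](C)(C)O[C@H]1C[C@@H](OC(C)=O)[C@H]2[C@H](O)CC(C)=CC[C@@]12C | intermediate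
21 | 4β-acetoxy-6α-(3,4,5-trimethoxybenzoate), 2β-silyloxy | CC(C)(C)[Si](C)(C)O[C@H]1C[C@@H](OC(C)=O)[C@H]2[C@H](OC(=O)c3cc(OC)c(OC)c(OC)c3)CC(C)=CC[C@@]12C | intermediate
22 | 4β-hydroxy-6α-(3,4,5-trimethoxybenzoate), 2β-silyloxy | CC(C)(C)[Si](C)(C)O[C@H]1C[C@@H](O)[C@H]2[C@H](OC(=O)c3cc(OC)c(OC)c(OC)c3)CC(C)=CC[C@@]12C | intermediate
23 | 4-ketone 6α-(3,4,5-trimethoxybenzoate), 5α-H, 2β-silyloxy | CC(C)(C)[Si](C)(C)O[C@H]1CC(=O)[C@H]2[C@H](OC(=O)c3cc(OC)c(OC)c(OC)c3)CC(C)=CC[C@@]12C | intermediate
24 | 4β-hydroxy-4α-isopropyl 6α-(3,4,5-trimethoxybenzoate), 2β-silyloxy | CC(C)(C)[Si](C)(C)O[C@H]1C[C@](O)(C(C)C)[C@H]2[C@H](OC(=O)c3cc(OC)c(OC)c(OC)c3)CC(C)=CC[C@@]12C | intermediate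
25 | 2β,4β-dihydroxy-4α-isopropyl 6α-(3,4,5-trimethoxybenzoate) | O[C@H]1C[C@](O)(C(C)C)[C@H]2[C@H](OC(=O)c3cc(OC)c(OC)c(OC)c3)CC(C)=CC[C@@]12C | intermediate
26 | CNP0112256.1: (1R,2S,4S,5R,6R) 2-angelate 6-(3,4,5-trimethoxybenzoate) of the cis-fused 4-isopropyl-1,8-dimethylhydroazul-8-ene-2,4,6-triol | C/C=C(/C)C(=O)O[C@H]1C[C@](O)(C(C)C)[C@H]2[C@H](OC(=O)c3cc(OC)c(OC)c(OC)c3)CC(C)=CC[C@@]12C | target

**Summary**

Total step count: 19. Longest linear sequence: 19 steps (1 to 26); 5 and 9 enter at steps 3 and 6.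

Steps most likely to fail:

Step 9 (ring closure). Reductive elimination through the eight-membered palladacycle may be slow, so that proton transfer to the extended C3 dienolate (closure at C5 or loss of the silyloxy group) or reduction of the C–I bond takes over. Fallback: 12 is silylated under kinetic control (LiN(i-Pr)2, Me3SiCl, THF, −78 °C) to the 2-(trimethylsilyloxy)diene F1. F1 is then cyclised under neutral conditions with Pd(PPh3)4 and Bu3SnF in toluene at reflux (tin enolate formed in situ from the enol silane), which makes the same C7–C8 bond and returns to 14.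

Step 12 (hydride shift). The silyl-activated epoxide may ionise without the C6–H shift, followed by migration of a C1 substituent or proton loss, or the product ketone may be enol-silylated and C8=C9 moved on hydrolysis. Fallback: 16 is oxidised with Dess–Martin periodinane to the epoxy ketone F2, and the C5–O bond of F2 is cleaved reductively with SmI2 (THF/MeOH, −78 °C), returning to 19. C4 keeps its configuration, but C5 then comes from protonation of a samarium enolate instead of a stereospecific shift and its configuration has to be confirmed before going on.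

Step 17 (isopropyl addition). Ketone 23 may enolise towards C5 with E1cB loss of the C6 aroyloxy group or epimerisation at C5, or the reagent may attack the ester. Fallback: the ester is introduced after the addition. Compound 20 is silylated (Et3SiCl, imidazole, DMF) to the 6-O-triethylsilyl acetate F3; the acetate is removed (K2CO3, MeOH) to give the alcohol F4; Dess–Martin oxidation gives the ketone F5; i-PrMgCl/CeCl3 at −78 °C gives the tertiary alcohol F6; pyridinium p-toluenesulfonate in MeOH removes only the triethylsilyl group to give the diol F7; and 3,4,5-trimethoxybenzoyl chloride (Et3N, DMAP) acylates the secondary C6 hydroxyl alone, returning to 24.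

**Further compounds**

F1 | step 9 | (4S,5R)-4-(tert-butyldimethylsilyloxy)-5-[(Z)-3-iodobut-2-en-1-yl]-5-methyl-1-[1-(trimethylsilyloxy)ethenyl]cyclopent-1-ene | C=C(O[Si](C)(C)C)C1=CC[C@H](O[Si](C)(C)C(C)(C)C)[C@]1(C)C/C=C(/C)I
F2 | step 12 | 4β,5β-epoxy 6-ketone, 2β-silyloxy, C8=C9 | CC(C)(C)[Si](C)(C)O[C@H]1C[C@H]3O[C@]32C(=O)CC(C)=CC[C@@]12C
F3 | step 17 | 4β-acetoxy-6α-(triethylsilyloxy) compound, 2β-silyloxy | CC(C)(C)[Si](C)(C)O[C@H]1C[C@@H](OC(C)=O)[C@H]2[C@H](O[Si](CC)(CC)CC)CC(C)=CC[C@@]12C
F4 | step 17 | 4β-hydroxy-6α-(triethylsilyloxy) compound, 2β-silyloxy | CC(C)(C)[Si](C)(C)O[C@H]1C[C@@H](O)[C@H]2[C@H](O[Si](CC)(CC)CC)CC(C)=CC[C@@]12C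
F5 | step 17 | 4-ketone 6α-triethylsilyl ether, 5α-H, 2β-silyloxy | CC(C)(C)[Si](C)(C)O[C@H]1CC(=O)[C@H]2[C@H](O[Si](CC)(CC)CC)CC(C)=CC[C@@]12C
F6 | step 17 | 4β-hydroxy-4α-isopropyl 6α-triethylsilyl ether, 2β-silyloxy | CC(C)(C)[Si](C)(C)O[C@H]1C[C@](O)(C(C)C)[C@H]2[C@H](O[Si](CC)(CC)CC)CC(C)=CC[C@@]12C
F7 | step 17 | 4β,6α-diol with 4α-isopropyl, 2β-silyloxy | CC(C)(C)[Si](C)(C)O[C@H]1C[C@](O)(C(C)C)[C@H]2[C@H](O)CC(C)=CC[C@@]12C
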